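**Plan** (labdane numbering: ring A = C1–C5 + C10, ring B = C5–C10; C11–C12 join C9 to the butenolide C13–C16; methyls C17 on C8, C18/C19 on C4, C20 on C10)
Cuts: the butenolide goes back to a 3-substituted furan. C11–C12 is cut as an allylic substitution. The 6β-acetate goes back through the C6 ketone to a C5=C6 silyl enol ether. A temporary oxygen is placed on C1, and last C9–C10 and C7–C8 are cut together.
Enabling feature: ring B holds sp2 C8=C9, an oxygen on C6 and the carbon C11 on C9. It is therefore the Diels–Alder adduct of a ring A 2-silyloxydiene (C10=C5–C6(OSi)=C7) and a C8≡C9 but-2-ynoate whose carbonyl carbon is C11 and whose ester oxygen sits on C1.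
Forward: a purchased ring A dione is given C20, C6–C7 and the ynoate, and one cycloaddition closes ring B and a temporary lactone. The lactone is then reduced, the C1 oxygen removed, the furylmethyl unit joined at C11, C6 adjusted, and the furan oxidised last.
Stereochemistry: C1 comes from a CBS reduction and C10 from C1 through the short tether, after which C1 is erased. C5 comes from α-face protonation and C6 from α-face hydride delivery.

Key step: step 7

Remark: the target SMILES is read as (5S,6R,10S), the normal labdane series with 5α-H, 6β-OAc and 10β-CH3. The descriptors α and β refer to the usual labdane drawing.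

Step 1
Reactants: 1 4,4-dimethylcyclohexane-1,3-dione
Product: 2 2,4,4-trimethylcyclohexane-1,3-dione
Conditions: MeI (1.1 equiv), aq. NaOH, 1,4-dioxane, reflux
Reagents that add atoms: iodomethane, CI
Why: C-alkylation of the stabilised 1,3-dione enolate with about one equivalent of MeI is the standard entry to 2-methylcyclohexane-1,3-diones, and the new C2 centre is enolisable and so of no stereochemical consequence.

Step 2
Reactants: 2 2,4,4-trimethylcyclohexane-1,3-dione
Product: 3 3-isobutoxy-2,6,6-trimethylcyclohex-2-en-1-one
Conditions: i-BuOH, p-TsOH (cat.), toluene, reflux, Dean–Stark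
Reagents that add atoms: 2-methylpropan-1-ol, CC(C)CO
Why: acid-catalysed vinylogous ester formation with azeotropic water removal should occur at the carbonyl remote from the gem-dimethyl carbon, because addition of the alcohol next to the quaternary centre is sterically disfavoured, which leaves the neopentyl ketone (future C5) free.

Step 3
Reactants: 3 3-isobutoxy-2,6,6-trimethylcyclohex-2-en-1-one; 4 ethyl vinyl ether
Product: 7 3-acetyl-2,4,4-trimethylcyclohex-2-en-1-one, via 1-ethoxyvinyllithium 5 (not isolated), via tertiary carbinol adduct 6 (not isolated)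
Conditions: 4, t-BuLi, THF, −78 → 0 °C; add 3, −78 °C → rt; then 2 M HCl, THF, rt
Reagents that add atoms: water, O
Why: Stork–Danheiser carbonyl transposition, in which the small acyl-anion equivalent adds 1,2 to the only free ketone and aqueous acid then unmasks the acetyl group and ionises the tertiary allylic alcohol, so that the ring carbonyl reappears at the former enol ether carbon (future C1) with the C5=C10 olefin in place.

Step 4
Reactants: 7 3-acetyl-2,4,4-trimethylcyclohex-2-en-1-one
Product: 8 (S)-3-acetyl-2,4,4-trimethylcyclohex-2-en-1-ol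
Conditions: (R)-Me-CBS oxazaborolidine (15 mol%), BH3·SMe2 (0.65 equiv), THF, −30 °C
Reagents that add atoms: none
Why: Corey–Bakshi–Shibata reduction, in which the planar ring enone binds the oxazaborolidine–borane complex with its alkenyl branch as the large group so that the (R)-catalyst gives the (S)-carbinol, while the acetyl carbonyl, twisted out of the olefin plane and flanked on both faces by the C4 gem-dimethyl and C10 methyl groups, should react much more slowly with the substoichiometric borane.

Step 5
Reactants: 8 (S)-3-acetyl-2,4,4-trimethylcyclohex-2-en-1-ol; 9 but-2-ynoic acid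
Product: 10 (S)-3-acetyl-2,4,4-trimethylcyclohex-2-en-1-yl but-2-ynoate
Conditions: DCC, DMAP (cat.), CH2Cl2, 0 °C
Reagents that add atoms: none
Why: Steglich esterification acylates the secondary allylic alcohol at oxygen under neutral conditions, so the C1–O bond and its configuration are untouched.

Step 6
Reactants: 10 (S)-3-acetyl-2,4,4-trimethylcyclohex-2-en-1-yl but-2-ynoate
Product: 11 (S)-3-[1-(tert-butyldimethylsilyloxy)vinyl]-2,4,4-trimethylcyclohex-2-en-1-yl but-2-ynoate
Conditions: TBSOTf, Et3N, CH2Cl2, 0 °C
Reagents that add atoms: tert-butyldimethylsilyl trifluoromethanesulfonate, CC(C)(C)[Si](C)(C)OS(=O)(=O)C(F)(F)F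
Why: soft enolisation of a methyl ketone with a silyl triflate and a tertiary amine, in which only the acetyl CH3 offers α-hydrogens, so the cross-conjugated 2-silyloxydiene is the enol silane expected and the less Lewis-basic ynoate ester is left alone.

Step 7
Reactants: 11 (S)-3-[1-(tert-butyldimethylsilyloxy)vinyl]-2,4,4-trimethylcyclohex-2-en-1-yl but-2-ynoate
Product: 12 (1S,10S)-tricyclic lactone (ring B 5,8-diene; 6-OTBS; C11 carbonyl bridged to the 1α-oxygen; 10β-methyl)
Conditions: BHT (cat.), N,O-bis(trimethylsilyl)acetamide (0.2 equiv), 1,2-dichlorobenzene (0.01 M), 150 °C, sealed tube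
Reagents that add atoms: none
Why: On heating, the electron-rich 2-silyloxydiene (C10=C5–C6(OSi)=C7) and the electron-poor ynoate (C8≡C9–C11=O) combine in a concerted, asynchronous, normal-electron-demand [4+2] cycloaddition that forms C7–C8 and C9–C10 in one event. The closest known reaction type is the thermal intramolecular Diels–Alder reaction of alkynoate esters of 3-vinylcyclohex-2-en-1-ols, which gives lactone-bridged octalins with an angular methyl group on a new quaternary carbon. Ring B closes as the six-membered cycloaddition ring (a cyclohexa-1,4-diene with olefins C5=C6 and C8=C9), and the three-atom tether C1–O–C11 ends up in a five-membered lactone (C1, O, C11, C9, C10) fused to ring A along C1–C10. The only new stereocentre, C10, is controlled by the (S)-carbinol carbon C1, because a tether this short can lay the alkyne only over the diene face that carries the C1 oxygen (the α face), so C9 bonds there and the methyl group is pushed to the β face. Regiochemistry is fixed by the tether and reinforced by polarity, since C7, the diene terminus with the largest HOMO coefficient, meets the β-carbon C8 of the ynoate, and a linear dienophile raises no endo/exo question. The step needs cycloaddition to win over 1,5-hydrogen shift, desilylation and intermolecular addition, which intramolecularity, the donor oxygen on C6, high dilution, a radical inhibitor and a silylating acid scavenger are meant to secure.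

Step 8
Reactants: 12 (1S,10S)-tricyclic lactone
Product: 13 1α,11-diol (6-OTBS 5,8-diene retained)
Conditions: LiAlH4, Et2O, 0 °C; Na2SO4·10H2O work-up
Reagents that add atoms: none
Why: hydride reduction of an α,β-unsaturated γ-lactone with a fully substituted β-carbon proceeds 1,2 to the allylic diol, and doing it before the enol ether is cleaved avoids a C6 ketone whose C7 hydrogens are also vinylogously activated by the C11 carbonyl, a situation that would invite migration of the C8=C9 olefin into conjugation with the ketone.

Step 9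
Reactants: 13 1α,11-diol
Product: 14 11-pivalate of the 1α,11-diol
Conditions: PivCl (1.1 equiv), pyridine, CH2Cl2, 0 °C
Reagents that add atoms: pivaloyl chloride, CC(C)(C)C(=O)Cl
Why: selective acylation works because the primary allylic C11 hydroxyl is far more accessible than the axial neopentyl 1α-hydroxyl, and the pivalate serves first as protecting group and later as leaving group, so that no C11 halide ever sits next to a free C1 alkoxide that could close a cyclic ether.

Step 10
Reactants: 14 11-pivalate of the 1α,11-diol
Product: 16 1α-O-(S-methyl dithiocarbonate) 11-pivalate, via potassium xanthate salt 15 (not isolated)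
Conditions: KN(SiMe3)2, THF, −78 °C; CS2; MeI, −78 → 0 °C
Reagents that add atoms: carbon disulfide, S=C=S; iodomethane, CI
Why: xanthate formation, the first half of the Barton–McCombie deoxygenation, relies on the small electrophile CS2 to capture the hindered alkoxide at low temperature faster than pivaloyl migration can occur.

Step 11
Reactants: 16 1α-O-(S-methyl dithiocarbonate) 11-pivalate
Product: 17 1-deoxy 11-pivalate (6-OTBS 5,8-diene; 10β-methyl)
Conditions: Bu3SnH (3 equiv, 0.5 M), AIBN (cat.), toluene, 90 °C
Reagents that add atoms: none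
Why: Barton–McCombie deoxygenation, in which stannyl radical attack at sulfur releases the secondary C1 radical, the concentrated stannane quenches it before the homoallyl–cyclopropylcarbinyl (1,2-vinyl shift) pathway can compete, and the C1 stereocentre that has done its work disappears.

Step 12
Reactants: 18 furan-3-ylmethanol
Product: 19 3-(chloromethyl)furan
Conditions: SOCl2, pyridine, Et2O, 0 °C
Reagents that add atoms: thionyl chloride, O=S(Cl)Cl
Why: chlorodehydroxylation of a primary heterobenzylic alcohol with SOCl2 buffered by pyridine is routine, and the chloride is used directly for Grignard formation.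

Step 13
Reactants: 17 1-deoxy 11-pivalate; 19 3-(chloromethyl)furan
Product: 21 6-(tert-butyldimethylsilyloxy)-15,16-epoxylabda-5,8,13(16),14-tetraene, via furan-3-ylmethylmagnesium chloride 20 (not isolated)
Conditions: 19, Mg, THF, 0 °C; then 17, Li2CuCl4 (5 mol%), THF, −20 °C → rt
Reagents that add atoms: none
Why: copper-catalysed allylic substitution of a primary allylic ester by a Grignard reagent, in which the cuprate formed from Li2CuCl4 couples through the CH2 carbon of the 3-furylmethyl unit, the pivaloyl carbonyl resists direct attack, and bond formation at C11 rather than at the γ-carbon C8 is expected because C8 is fully substituted.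

Step 14
Reactants: 21 6-(tert-butyldimethylsilyloxy)-15,16-epoxylabda-5,8,13(16),14-tetraene
Product: 22 15,16-epoxylabda-8,13(16),14-trien-6-one (5α-H)
Conditions: TBAF, AcOH, THF, 0 °C
Reagents that add atoms: none
Why: buffered fluoride cleavage of the silyl enol ether mirrors the mild hydrolysis of Birch-type 1-alkoxycyclohexa-1,4-dienes to β,γ-unsaturated ketones, so the tetrasubstituted C8=C9 olefin should stay in place, and C5 is protonated on the α face because the β face is covered by the axial C10 and 4β methyl groups, giving the trans ring fusion that is also the thermodynamically preferred one.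

Step 15
Reactants: 22 15,16-epoxylabda-8,13(16),14-trien-6-one
Product: 23 15,16-epoxylabda-8,13(16),14-trien-6β-ol
Conditions: LiAlH4, Et2O, −20 → 0 °C
Reagents that add atoms: none
Why: hydride reduction under steric approach control, in which the β face of the C6 carbonyl is blocked by the syn-axial C10 and 4β methyl groups, so hydride arrives from the α face and gives the axial 6β-alcohol.

Step 16
Reactants: 23 15,16-epoxylabda-8,13(16),14-trien-6β-ol
Product: 24 6β-acetoxy-15,16-epoxylabda-8,13(16),14-triene
Conditions: Ac2O, DMAP, pyridine, 50 °C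
Reagents that add atoms: acetic anhydride, CC(=O)OC(C)=O
Why: DMAP-catalysed acetylation with gentle warming overcomes the hindrance of the axial 6β-hydroxyl and touches neither the furan nor the olefin.

Step 17
Reactants: 24 6β-acetoxy-15,16-epoxylabda-8,13(16),14-triene
Product: 26 6β-acetoxy-16-hydroxylabda-8,13-dien-15,16-olide (C16 epimers), via furan endoperoxide 25 (not isolated)
Conditions: O2, hν (visible), rose bengal (polymer-bound), i-Pr2NEt, CH2Cl2, −78 °C → rt
Reagents that add atoms: dioxygen, O=O
Why: singlet-oxygen [4+2] addition to the furan followed by Kornblum–DeLaMare-type fragmentation, in which the hindered amine removes the less encumbered bridgehead hydrogen on C15 and so places the carbonyl at C15 and the hydroxyl at C16, while at −78 °C the furan is consumed faster than a shielded tetrasubstituted ring olefin undergoes the ene reaction, as is known for substrates carrying a 2,6,6-trimethylcyclohexenyl unit.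

Step 18
Reactants: 26 6β-acetoxy-16-hydroxylabda-8,13-dien-15,16-olide
Product: 28 (5S,6R,10S)-6β-acetoxylabda-8,13-dien-15,16-olide (target), via Z-hydroxy acid 27 (not isolated)
Conditions: NaBH4, EtOH, 0 °C; then 1 M HCl
Reagents that add atoms: none
Why: the hydroxybutenolide reacts through its ring-opened aldehyde form, borohydride reduces C16 to the primary alcohol, and acidification closes the (Z)-hydroxy acid to the 4-substituted furan-2(5H)-one without affecting the hindered acetate.

**Compound list**
1 | 4,4-dimethylcyclohexane-1,3-dione | CC1(C)CCC(=O)CC1=O | starting material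
2 | 2,4,4-trimethylcyclohexane-1,3-dione (C2 enolisable, no fixed configuration) | CC1C(=O)CCC(C)(C)C1=O | intermediate
3 | 3-isobutoxy-2,6,6-trimethylcyclohex-2-en-1-one | CC1=C(OCC(C)C)CCC(C)(C)C1=O | intermediate
4 | ethyl vinyl ether | C=COCC | starting material
5 | 1-ethoxyvinyllithium | [Li]C(=C)OCC | intermediate
6 | 1-(1-ethoxyvinyl)-3-isobutoxy-2,6,6-trimethylcyclohex-2-en-1-ol (racemic; lithium alkoxide in the flask) | CCOC(=C)C1(O)C(C)=C(OCC(C)C)CCC1(C)C | intermediate
7 | 3-acetyl-2,4,4-trimethylcyclohex-2-en-1-one | CC(=O)C1=C(C)C(=O)CCC1(C)C | intermediate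
8 | (S)-3-acetyl-2,4,4-trimethylcyclohex-2-en-1-ol | O[C@H]1CCC(C)(C)C(C(C)=O)=C1C | intermediate
9 | but-2-ynoic acid | CC#CC(=O)O | starting material
10 | (S)-3-acetyl-2,4,4-trimethylcyclohex-2-en-1-yl but-2-ynoate | CC#CC(=O)O[C@H]1CCC(C)(C)C(C(C)=O)=C1C | intermediate
11 | (S)-3-[1-(tert-butyldimethylsilyloxy)vinyl]-2,4,4-trimethylcyclohex-2-en-1-yl but-2-ynoate | CC#CC(=O)O[C@H]1CCC(C)(C)C(C(=C)O[Si](C)(C)C(C)(C)C)=C1C | intermediate
12 | (1S,10S)-tricyclic lactone: rings A/B with C5=C6 and C8=C9 olefins, 6-OTBS, methyls on C4 (two), C8 and C10 (β), γ-lactone C9–C11(=O)–O–C1 through the 1α-oxygen | CC1=C2C(=O)O[C@H]3CCC(C)(C)C(=C(O[Si](C)(C)C(C)(C)C)C1)[C@@]23C | intermediate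
13 | 1α,11-diol: C9–CH2OH, 1α-OH, 6-OTBS 5,8-diene, 10β-methyl | CC1=C(CO)[C@@]2(C)[C@@H](O)CCC(C)(C)C2=C(O[Si](C)(C)C(C)(C)C)C1 | intermediate
14 | 11-pivalate of 13 (1α-OH free) | CC1=C(COC(=O)C(C)(C)C)[C@@]2(C)[C@@H](O)CCC(C)(C)C2=C(O[Si](C)(C)C(C)(C)C)C1 | intermediate
15 | potassium 1α-O-dithiocarbonate (xanthate salt) of 14 | CC1=C(COC(=O)C(C)(C)C)[C@@]2(C)[C@@H](OC(=S)[S-])CCC(C)(C)C2=C(O[Si](C)(C)C(C)(C)C)C1.[K+] | intermediate
16 | 1α-O-(S-methyl dithiocarbonate) of 14 | CC1=C(COC(=O)C(C)(C)C)[C@@]2(C)[C@@H](OC(=S)SC)CCC(C)(C)C2=C(O[Si](C)(C)C(C)(C)C)C1 | intermediate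
17 | 1-deoxy 11-pivalate: C1 is CH2, 6-OTBS 5,8-diene, 10β-methyl | CC1=C(COC(=O)C(C)(C)C)[C@@]2(C)CCCC(C)(C)C2=C(O[Si](C)(C)C(C)(C)C)C1 | intermediate
18 | furan-3-ylmethanol | OCc1ccoc1 | starting material
19 | 3-(chloromethyl)furan | ClCc1ccoc1 | intermediate
20 | (furan-3-ylmethyl)magnesium chloride | Cl[Mg]Cc1ccoc1 | intermediate
21 | 6-(tert-butyldimethylsilyloxy)-15,16-epoxylabda-5,8,13(16),14-tetraene (10β-methyl) | CC1=C(CCc2ccoc2)[C@@]2(C)CCCC(C)(C)C2=C(O[Si](C)(C)C(C)(C)C)C1 | intermediate
22 | 15,16-epoxylabda-8,13(16),14-trien-6-one (5α-H, 10β-methyl) | CC1=C(CCc2ccoc2)[C@@]2(C)CCCC(C)(C)[C@@H]2C(=O)C1 | intermediate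
23 | 15,16-epoxylabda-8,13(16),14-trien-6β-ol | CC1=C(CCc2ccoc2)[C@@]2(C)CCCC(C)(C)[C@@H]2[C@H](O)C1 | intermediate
24 | 6β-acetoxy-15,16-epoxylabda-8,13(16),14-triene | CC1=C(CCc2ccoc2)[C@@]2(C)CCCC(C)(C)[C@@H]2[C@H](OC(C)=O)C1 | intermediate
25 | endoperoxide of 24 (O2 bridged across C15 and C16 of the furan; mixture at the new centres) | CC1=C(CCC2=CC3OOC2O3)[C@@]2(C)CCCC(C)(C)[C@@H]2[C@H](OC(C)=O)C1 | intermediate
26 | 6β-acetoxy-16-hydroxylabda-8,13-dien-15,16-olide (C16 epimers) | CC1=C(CCC2=CC(=O)OC2O)[C@@]2(C)CCCC(C)(C)[C@@H]2[C@H](OC(C)=O)C1 | intermediate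
27 | (13Z)-6β-acetoxy-16-hydroxylabda-8,13-dien-15-oic acid | CC1=C(CC/C(CO)=C/C(=O)O)[C@@]2(C)CCCC(C)(C)[C@@H]2[C@H](OC(C)=O)C1 | intermediate
28 | (5S,6R,10S)-6β-acetoxylabda-8,13-dien-15,16-olide | CC(=O)O[C@@H]1CC(C)=C(CCC2=CC(=O)OC2)[C@@]2(C)CCCC(C)(C)[C@H]12 | target

**Step count**
Total steps: 18. The longest linear sequence is 17 steps (steps 1–11 and 13–18). Step 12 is a one-step side branch.

**Steps most likely to fail**

Risk 1 (step 7). The diene is twisted by the clash between the silyloxy group and the C4 gem-dimethyl group, and its C10 terminus is fully substituted. Cycloaddition may therefore be outrun by a 1,5-hydrogen shift from the C10 methyl group to C7, by loss of the silyl group, or by thermal loss of but-2-ynoic acid. The fallback forms the same two bonds but changes the activating group on the alkyne so that no heating is needed. It sets out from 8.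
- Commercial ethynyl p-tolyl sulfone is deprotonated (n-BuLi, THF, −78 °C) and carboxylated with CO2 to 3-(p-tolylsulfonyl)prop-2-ynoic acid F1.
- DCC coupling of this acid with 8 gives the sulfonyl ynoate keto ester F2.
- TBSOTf with the non-nucleophilic base i-Pr2NEt (CH2Cl2, −78 °C) gives the sulfonyl ynoate silyloxydiene F3.
- This diene should cyclise on warming to room temperature to the 8-(p-tolylsulfonyl) tricyclic lactone F4.
- Me2CuLi (Et2O, −78 °C) exchanges the sulfonyl group for the C17 methyl group by conjugate addition–elimination, which comes back to the route at 12.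

Risk 2 (step 13). Substitution at the hindered allylic pivalate may be slow. Attack of the Grignard reagent at the ester carbonyl, or homocoupling of the furylmethyl reagent, could then take over. The fallback moves the fragment union from C11–C12 to C12–C13 and from copper to palladium catalysis. It sets out from 17.
- i-Bu2AlH (CH2Cl2, −78 °C) frees the C11 allylic alcohol F5.
- MnO2 (CH2Cl2) oxidises it to the C11 enal F6.
- Ph3P=CH2 (THF) converts the aldehyde into the 9-vinyl diene F7.
- 9-BBN adds only to the terminal carbon C12 to give the B-alkyl-9-BBN borane F8.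
- B-alkyl Suzuki–Miyaura coupling with commercial 3-bromofuran (PdCl2(dppf), K3PO4, DMF–THF–H2O) comes back to the route at 21.

Risk 3 (step 4). Chemoselectivity may be incomplete, with competing reduction of the acetyl carbonyl. The fallback masks the acetyl group as an alkyne during the asymmetric reduction. It sets out from 3.
- Commercial lithium (trimethylsilyl)acetylide adds (THF, −78 °C → rt) to give the tertiary propargylic carbinol F9.
- Aqueous HCl transposes this carbinol to 2,4,4-trimethyl-3-[(trimethylsilyl)ethynyl]cyclohex-2-en-1-one F10, in which the ring ketone is the only carbonyl.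
- CBS reduction with the (R)-catalyst gives (S)-2,4,4-trimethyl-3-[(trimethylsilyl)ethynyl]cyclohex-2-en-1-ol F11.
- K2CO3 in MeOH removes the silyl group to give (S)-3-ethynyl-2,4,4-trimethylcyclohex-2-en-1-ol F12.
- Gold-catalysed Markovnikov hydration (Ph3PAuNTf2 cat., aqueous 1,4-dioxane) comes back to the route at 8.

**Further compounds**
F1 | step 7 | 3-(p-tolylsulfonyl)prop-2-ynoic acid | Cc1ccc(cc1)S(=O)(=O)C#CC(=O)O
F2 | step 7 | (S)-3-acetyl-2,4,4-trimethylcyclohex-2-en-1-yl 3-(p-tolylsulfonyl)prop-2-ynoate | Cc1ccc(cc1)S(=O)(=O)C#CC(=O)O[C@H]1CCC(C)(C)C(C(C)=O)=C1C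
F3 | step 7 | (S)-3-[1-(tert-butyldimethylsilyloxy)vinyl]-2,4,4-trimethylcyclohex-2-en-1-yl 3-(p-tolylsulfonyl)prop-2-ynoate | Cc1ccc(cc1)S(=O)(=O)C#CC(=O)O[C@H]1CCC(C)(C)C(C(=C)O[Si](C)(C)C(C)(C)C)=C1C
F4 | step 7 | 8-(p-tolylsulfonyl) analogue of lactone 12 (sulfonyl group in place of the C17 methyl) | Cc1ccc(cc1)S(=O)(=O)C1=C2C(=O)O[C@H]3CCC(C)(C)C(=C(O[Si](C)(C)C(C)(C)C)C1)[C@@]23C
F5 | step 13 | C11 allylic alcohol (depivaloylated 17) | CC1=C(CO)[C@@]2(C)CCCC(C)(C)C2=C(O[Si](C)(C)C(C)(C)C)C1
F6 | step 13 | C11 enal | CC1=C(C=O)[C@@]2(C)CCCC(C)(C)C2=C(O[Si](C)(C)C(C)(C)C)C1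
F7 | step 13 | 9-vinyl diene (C11=C12) | CC1=C(C=C)[C@@]2(C)CCCC(C)(C)C2=C(O[Si](C)(C)C(C)(C)C)C1
F8 | step 13 | B-alkyl-9-BBN borane (boron on C12) | CC1=C(CCB2C3CCCC2CCC3)[C@@]2(C)CCCC(C)(C)C2=C(O[Si](C)(C)C(C)(C)C)C1
F9 | step 4 | 3-isobutoxy-2,6,6-trimethyl-1-[(trimethylsilyl)ethynyl]cyclohex-2-en-1-ol (racemic) | CC(C)COC1=C(C)C(O)(C#C[Si](C)(C)C)C(C)(C)CC1
F10 | step 4 | 2,4,4-trimethyl-3-[(trimethylsilyl)ethynyl]cyclohex-2-en-1-one | CC1=C(C#C[Si](C)(C)C)C(C)(C)CCC1=O
F11 | step 4 | (S)-2,4,4-trimethyl-3-[(trimethylsilyl)ethynyl]cyclohex-2-en-1-ol | O[C@H]1CCC(C)(C)C(C#C[Si](C)(C)C)=C1C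
F12 | step 4 | (S)-3-ethynyl-2,4,4-trimethylcyclohex-2-en-1-ol | O[C@H]1CCC(C)(C)C(C#C)=C1C
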